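**Strategy.** The target is cut at the bond between benzofuran C5 and furofuran C2, giving a syringyl furofuran lactol acetate and a cis-2-aryl-2,3-dihydrobenzofuran. The route rests on reading the five-membered ring O1–C2–C3–C3a–C7a, whose C3 bears an exocyclic one-carbon substituent beside the aryl-bearing C2, as a 2-arylchroman-4-one from which the ketone carbon C4 has been pushed out of the ring. Irradiation of an enantiopure 3-diazoflavanone in methanol contracts the pyranone, forms the C3–C3a bond, turns C4 into the exocyclic ester carbon and sets C3 cis to the C2 aryl group by kinetic protonation, all in one operation. The precursor is a 2R-flavanone carrying a diazo group at C3 and a silyl-protected guaiacyl group at C2.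

Key step: step 6

Remark 1: the target is read as the 2,3-cis dihydrobenzofuran (2S,3S) joined to a pinoresinol-type furofuran (1R,2S,5R,6S in 3,7-dioxabicyclo[3.3.0]octane numbering, both aryl groups exo).
Remark 2 (assumption): the (R)-pyridine-oxazoline ligand is taken to give the 2S flavanone, by analogy with the facial preference of this catalyst class on cyclic enones; if the sense were opposite, the antipodal ligand would be used with no other change.
Remark 3: the aryl silyl ether is kept only as far as alcohol 16 and is then exchanged for acetate, because KHF2 (step 10) and BF3·OEt2 (step 16) would not leave it in place. An acylated phenol also makes the benzylic C2–O1 bond and the guaiacyl ring less prone to ionisation and electrophilic attack.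

**Step 1**
Reactants: 1 1-(2-hydroxy-3-methoxyphenyl)ethanone
Product: 3 8-methoxy-4H-chromen-4-one, via enaminone 2 (not isolated)
Conditions: Me2NCH(OMe)2, 100 °C; then conc. HCl, CH2Cl2, 40 °C
Reagents that add atoms: N,N-dimethylformamide dimethyl acetal, COC(OC)N(C)C
Why: Condensation of the methyl ketone with the amide acetal gives the enaminone, and acid closes the pyranone by phenol addition and loss of dimethylamine (enaminone route to chromones); no stereocentre is formed.

**Step 2**
Reactants: 4 4-bromo-2-methoxyphenol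
Product: 5 (4-bromo-2-methoxyphenoxy)(tert-butyl)dimethylsilane
Conditions: TBSCl, imidazole, DMF, rt
Reagents that add atoms: tert-butyldimethylsilyl chloride, CC(C)(C)[Si](C)(C)Cl
Why: Imidazole-mediated silylation of the phenol gives a group that tolerates the organolithium, the palladium step and the amide base.

**Step 3**
Reactants: 5 (4-bromo-2-methoxyphenoxy)(tert-butyl)dimethylsilane
Product: 8 [4-(tert-butyldimethylsilyloxy)-3-methoxyphenyl]boronic acid, via aryllithium 6 (not isolated), via lithium triisopropoxyborate 7 (not isolated)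
Conditions: n-BuLi, THF, −78 °C; B(Oi-Pr)3, −78 °C → rt; aq. NH4Cl
Reagents that add atoms: n-BuLi, [Li]CCCC (lithium kept only in 6 and 7); triisopropyl borate, CC(C)OB(OC(C)C)OC(C)C; water, O
Why: Bromine–lithium exchange, trapping of the aryllithium by the borate ester and mild hydrolysis of the ate complex give the boronic acid (lithiation–borylation), the para silyloxy group being out of reach for silyl migration.

**Step 4**
Reactants: 3 8-methoxy-4H-chromen-4-one; 8 [4-(tert-butyldimethylsilyloxy)-3-methoxyphenyl]boronic acid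
Product: 9 (2S)-2-[4-(tert-butyldimethylsilyloxy)-3-methoxyphenyl]-8-methoxy-2,3-dihydro-4H-chromen-4-one
Conditions: Pd(OCOCF3)2 (5 mol%), (R)-4-tert-butyl-2-(pyridin-2-yl)-4,5-dihydrooxazole (6 mol%), NH4PF6 (30 mol%), H2O (5 equiv), ClCH2CH2Cl, 60 °C
Reagents that add atoms: none
Why: Asymmetric conjugate addition of the arylboronic acid to the chromone, catalysed by a cationic divalent palladium complex of the pyridine-oxazoline, transfers the aryl group to C2 on the enone face left open by the tert-butyl group and so sets C2 as S, water protonating the palladium enolate.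

**Step 5**
Reactants: 9 (2S)-2-[4-(tert-butyldimethylsilyloxy)-3-methoxyphenyl]-8-methoxy-2,3-dihydro-4H-chromen-4-one
Product: 12 (2R)-2-[4-(tert-butyldimethylsilyloxy)-3-methoxyphenyl]-3-diazo-8-methoxy-2,3-dihydro-4H-chromen-4-one, via lithium enolate 10 (not isolated), via 3-trifluoroacetylflavanone 11 (not isolated)
Conditions: LiN(SiMe3)2, THF, −78 °C; CF3CO2CH2CF3, −78 °C; then 4-AcNHC6H4SO2N3, Et3N, H2O, MeCN, rt
Reagents that add atoms: 4-acetamidobenzenesulfonyl azide, CC(=O)Nc1ccc(cc1)S(=O)(=O)N=[N+]=[N-]; 2,2,2-trifluoroethyl trifluoroacetate, O=C(OCC(F)(F)F)C(F)(F)F (acyl group kept only in 11); LiN(SiMe3)2, [Li]N([Si](C)(C)C)[Si](C)(C)C (lithium kept only in 10)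
Why: The lithium enolate, formed and trapped at −78 °C, is trifluoroacetylated (Claisen-type acylation) and the activated diketone then accepts the diazo group from the sulfonyl azide under triethylamine with loss of the trifluoroacetyl group (deacylative Regitz diazo transfer), conditions mild enough to avoid retro-oxa-Michael opening and racemisation at C2; the descriptor at C2 changes to R only because the diazo carbon now outranks the aryl group.

**Step 6**
Reactants: 12 (2R)-2-[4-(tert-butyldimethylsilyloxy)-3-methoxyphenyl]-3-diazo-8-methoxy-2,3-dihydro-4H-chromen-4-one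
Product: 15 methyl (2S,3R)-2-[4-(tert-butyldimethylsilyloxy)-3-methoxyphenyl]-7-methoxy-2,3-dihydro-1-benzofuran-3-carboxylate (2,3-cis), via aryl ketene 13 (not isolated), via ester enol 14 (not isolated)
Conditions: hν (365 nm), degassed MeOH (0.01 M), 0 °C; evaporation without acid or base
Reagents that add atoms: methanol, CO
Why: Excitation of the diazo ketone, which the ring locks in the s-cis geometry, expels N2 while the benzo carbon (C4a of the chromanone, C3a of the product) shifts from the carbonyl carbon to C3, giving ketene 13 (photochemical Wolff rearrangement, the closest precedent being the ring contraction of 3-diazochroman-4-ones and other cyclic 2-diazo ketones). The ring O1–C2–C3–C3a–C7a is therefore closed by contraction of the pyranone through a 1,2-shift and not by a cyclisation, the new bond being C3–C3a. Methanol adds to the ketene to give ester enol 14, and its ketonisation creates the C3 stereocentre: the proton reaches the exocyclic enol on the face remote from the C2 aryl group, so the ester ends up cis to that group (substrate control from C2). C2 takes no part, so the configuration set in step 4 is carried over unchanged. The step needs rearrangement to win over hydrogen shift from C2 (which would give the flavone) and over O–H insertion, which the concerted path open to the rigid s-cis diazo ketone secures, and it needs kinetic ketonisation, which cold, base-free methanol and a neutral work-up secure.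

**Step 7**
Reactants: 15 methyl (2S,3R)-2-[4-(tert-butyldimethylsilyloxy)-3-methoxyphenyl]-7-methoxy-2,3-dihydro-1-benzofuran-3-carboxylate
Product: 16 [(2S,3S)-2-[4-(tert-butyldimethylsilyloxy)-3-methoxyphenyl]-7-methoxy-2,3-dihydro-1-benzofuran-3-yl]methanol
Conditions: i-Bu2AlH (3 equiv), CH2Cl2, −78 → −30 °C; aq. KNaC4H4O6
Reagents that add atoms: none
Why: Hydride reduction of the ester by the Lewis-acidic, non-basic aluminium hydride at low temperature gives the primary alcohol without enolisation, so the cis relationship at C2/C3 is kept.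

**Step 8**
Reactants: 16 [(2S,3S)-2-[4-(tert-butyldimethylsilyloxy)-3-methoxyphenyl]-7-methoxy-2,3-dihydro-1-benzofuran-3-yl]methanol
Product: 18 [(2S,3S)-2-(4-acetoxy-3-methoxyphenyl)-7-methoxy-2,3-dihydro-1-benzofuran-3-yl]methyl acetate, via desilylated diol 17 (not isolated)
Conditions: Bu4NF, THF, 0 °C; then Ac2O, Et3N, DMAP, 0 °C → rt
Reagents that add atoms: acetic anhydride, CC(=O)OC(C)=O
Why: Fluoride cleaves the aryl silyl ether (desilylation) and the phenol and the primary alcohol are acetylated in the same flask (DMAP-catalysed acylation), which removes the fluoride-labile group before step 10 and deactivates the guaiacyl ring and the benzylic C2–O1 bond toward the Lewis acid of step 16.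

**Step 9**
Reactants: 18 [(2S,3S)-2-(4-acetoxy-3-methoxyphenyl)-7-methoxy-2,3-dihydro-1-benzofuran-3-yl]methyl acetate
Product: 19 [(2S,3S)-2-(4-acetoxy-3-methoxyphenyl)-7-methoxy-5-(4,4,5,5-tetramethyl-1,3,2-dioxaborolan-2-yl)-2,3-dihydro-1-benzofuran-3-yl]methyl acetate
Conditions: [Ir(cod)OMe]2 (2.5 mol%), 4,4'-di-tert-butyl-2,2'-bipyridine (5 mol%), B2pin2 (1.0 equiv), THF, 65 °C
Reagents that add atoms: bis(pinacolato)diboron, CC1(C)OB(OC1(C)C)B1OC(C)(C)C(C)(C)O1
Why: Iridium-catalysed aromatic C–H borylation is ruled by sterics: on ring A only C5–H has no ortho substituent (C4–H lies next to the ring fusion, C6–H next to OMe) and every C–H of the guaiacyl ring is ortho to a substituent, so boron should go to C5.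

**Step 10**
Reactants: 19 [(2S,3S)-2-(4-acetoxy-3-methoxyphenyl)-7-methoxy-5-(4,4,5,5-tetramethyl-1,3,2-dioxaborolan-2-yl)-2,3-dihydro-1-benzofuran-3-yl]methyl acetate
Product: 20 potassium [(2S,3S)-3-(acetoxymethyl)-2-(4-acetoxy-3-methoxyphenyl)-7-methoxy-2,3-dihydro-1-benzofuran-5-yl]trifluoroborate
Conditions: KHF2 (4 equiv), MeOH/H2O, 0 °C → rt
Reagents that add atoms: potassium hydrogen difluoride, [K+].F[H-]F
Why: Exchange of the pinacol ester for fluoride with KHF2 gives the crystalline trifluoroborate salt (standard boronate-to-trifluoroborate conversion), the weakly acidic bifluoride medium leaving both acetates in place.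

**Step 11**
Reactants: 21 syringaldehyde (4-hydroxy-3,5-dimethoxybenzaldehyde)
Product: 22 4-formyl-2,6-dimethoxyphenyl 2,2-dimethylpropanoate
Conditions: t-BuCOCl, Et3N, DMAP, CH2Cl2, 0 °C → rt
Reagents that add atoms: pivaloyl chloride, CC(C)(C)C(Cl)=O
Why: Acylation of the phenol gives a hindered ester that tolerates the lithium enolate of step 13 and is removed by the hydride of step 14.

**Step 12**
Reactants: 23 (5R)-5-{[(1R,2S,5R)-5-methyl-2-(propan-2-yl)cyclohexyl]oxy}furan-2(5H)-one (commercial menthyloxy butenolide)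
Product: 24 (4S,5R)-4-(1,3-dioxolan-2-yl)-5-{[(1R,2S,5R)-5-methyl-2-(propan-2-yl)cyclohexyl]oxy}oxolan-2-one
Conditions: hν (350 nm), Ph2CO (10 mol%), 1,3-dioxolane (solvent), rt, degassed
Reagents that add atoms: 1,3-dioxolane, C1COCO1
Why: Benzophenone-sensitised hydrogen abstraction gives the 2-dioxolanyl radical, which adds to C4 of the butenolide anti to the bulky menthyloxy group at C5 (photochemical radical conjugate addition of 1,3-dioxolane to 5-substituted butenolides), setting C4 as S and placing a masked aldehyde at the future furofuran C2.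

**Step 13**
Reactants: 24 (4S,5R)-4-(1,3-dioxolan-2-yl)-5-menthyloxyoxolan-2-one; 22 4-formyl-2,6-dimethoxyphenyl 2,2-dimethylpropanoate
Product: 26 (3S,4S,5R)-3-{[3,5-dimethoxy-4-(pivaloyloxy)phenyl](hydroxy)methyl}-4-(1,3-dioxolan-2-yl)-5-menthyloxyoxolan-2-one (carbinol epimers), via lactone lithium enolate 25 (not isolated)
Conditions: LiN(i-Pr)2, THF, −78 °C; then 22, −78 °C; AcOH
Reagents that add atoms: LiN(i-Pr)2, [Li]N(C(C)C)C(C)C (lithium kept only in 25)
Why: Aldol addition of the lithium enolate, in which the aldehyde approaches C3 anti to the C4 dioxolanyl group and sets C3 as S, while the carbinol carbon forms as an epimer mixture that step 14 erases.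

**Step 14**
Reactants: 26 (3S,4S,5R)-3-{[3,5-dimethoxy-4-(pivaloyloxy)phenyl](hydroxy)methyl}-4-(1,3-dioxolan-2-yl)-5-menthyloxyoxolan-2-one
Product: 28 (1R,5R,6S)-6-(4-hydroxy-3,5-dimethoxyphenyl)-3,7-dioxabicyclo[3.3.0]octan-2-ol (both anomers), via tetraol 27 (not isolated)
Conditions: LiAlH4, THF, 0 °C → rt; EtOAc quench; then aq. HCl (to 1 M), THF, rt
Reagents that add atoms: water, O
Why: LiAlH4 reduces the pseudo-ester to the 1,4-diol with release of menthol and cleaves the pivalate, and in aqueous acid the p-hydroxybenzylic carbinol ionises and is captured by the C8 hydroxyl (furofuran numbering) under thermodynamic control, which places the aryl group exo at C6 (S), while the dioxolane is exchanged for the C4 hydroxyl and hydrolysed to the lactol (acid-catalysed benzylic etherification and transacetalisation, as used for furofuran lignans).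

**Step 15**
Reactants: 28 (1R,5R,6S)-6-(4-hydroxy-3,5-dimethoxyphenyl)-3,7-dioxabicyclo[3.3.0]octan-2-ol
Product: 29 (1R,5R,6S)-6-(4-acetoxy-3,5-dimethoxyphenyl)-3,7-dioxabicyclo[3.3.0]octan-2-yl acetate (both anomers)
Conditions: Ac2O, pyridine, DMAP, CH2Cl2, 0 °C → rt
Reagents that add atoms: acetic anhydride, CC(=O)OC(C)=O
Why: DMAP-catalysed acetylation of the phenol and of the lactol hydroxyl gives an anomeric acetate as leaving group and an electron-poorer aryl group that resists benzylic ionisation at C6.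

**Step 16**
Reactants: 20 potassium [(2S,3S)-3-(acetoxymethyl)-2-(4-acetoxy-3-methoxyphenyl)-7-methoxy-2,3-dihydro-1-benzofuran-5-yl]trifluoroborate; 29 (1R,5R,6S)-6-(4-acetoxy-3,5-dimethoxyphenyl)-3,7-dioxabicyclo[3.3.0]octan-2-yl acetate (1.3 equiv)
Product: 32 [(2S,3S)-2-(4-acetoxy-3-methoxyphenyl)-5-[(1R,2S,5R,6S)-6-(4-acetoxy-3,5-dimethoxyphenyl)-3,7-dioxabicyclo[3.3.0]octan-2-yl]-7-methoxy-2,3-dihydro-1-benzofuran-3-yl]methyl acetate, via aryldifluoroborane 30 (not isolated), via oxocarbenium ion 31 (not isolated)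
Conditions: BF3·OEt2 (4 equiv), MeCN/CH2Cl2, −40 → 0 °C; aq. NaHCO3
Reagents that add atoms: none
Why: BF3·OEt2 takes fluoride from 20 to give aryldifluoroborane 30 and ionises the anomeric acetate of 29 to oxocarbenium ion 31, which is attacked by the boron-bearing C5 (ipso substitution, the Lewis-acid coupling of potassium organotrifluoroborates with acetals) from the convex exo face of the cis-fused bicycle, setting furofuran C2 as S with the aryl group exo, while the acyl groups on both phenols hold back benzylic ionisation.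

**Step 17**
Reactants: 32 [(2S,3S)-2-(4-acetoxy-3-methoxyphenyl)-5-[(1R,2S,5R,6S)-6-(4-acetoxy-3,5-dimethoxyphenyl)-3,7-dioxabicyclo[3.3.0]octan-2-yl]-7-methoxy-2,3-dihydro-1-benzofuran-3-yl]methyl acetate
Product: 33 4-[(2S,3S)-5-[(1R,2S,5R,6S)-6-(4-hydroxy-3,5-dimethoxyphenyl)-3,7-dioxabicyclo[3.3.0]octan-2-yl]-3-(hydroxymethyl)-7-methoxy-2,3-dihydro-1-benzofuran-2-yl]-2-methoxyphenol (target)
Conditions: K2CO3 (0.2 equiv), MeOH, 0 °C → rt; aq. NH4Cl
Reagents that add atoms: none
Why: Base-catalysed transesterification to methanol (Zemplén-type deacetylation) removes the three acetates under conditions too mild to open the dihydrobenzofuran through a quinone methide, so no stereocentre is touched.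

**Compound list**

1 | 1-(2-hydroxy-3-methoxyphenyl)ethanone | CC(=O)c1cccc(OC)c1O | starting material
2 | (E)-3-(dimethylamino)-1-(2-hydroxy-3-methoxyphenyl)prop-2-en-1-one | CN(C)/C=C/C(=O)c1cccc(OC)c1O | intermediate (not isolated)
3 | 8-methoxy-4H-chromen-4-one | COc1cccc2c1OC=CC2=O | intermediate
4 | 4-bromo-2-methoxyphenol | COc1cc(Br)ccc1O | starting material
5 | (4-bromo-2-methoxyphenoxy)(tert-butyl)dimethylsilane | COc1cc(Br)ccc1O[Si](C)(C)C(C)(C)C | intermediate
6 | [4-(tert-butyldimethylsilyloxy)-3-methoxyphenyl]lithium | COc1cc([Li])ccc1O[Si](C)(C)C(C)(C)C | intermediate (not isolated)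
7 | lithium [4-(tert-butyldimethylsilyloxy)-3-methoxyphenyl]tri(propan-2-yloxy)borate | [Li+].COc1cc([B-](OC(C)C)(OC(C)C)OC(C)C)ccc1O[Si](C)(C)C(C)(C)C | intermediate (not isolated)
8 | [4-(tert-butyldimethylsilyloxy)-3-methoxyphenyl]boronic acid | COc1cc(B(O)O)ccc1O[Si](C)(C)C(C)(C)C | intermediate
9 | (2S)-2-[4-(tert-butyldimethylsilyloxy)-3-methoxyphenyl]-8-methoxy-2,3-dihydro-4H-chromen-4-one | COc1cc([C@H]2Oc3c(OC)cccc3C(=O)C2)ccc1O[Si](C)(C)C(C)(C)C | intermediate
10 | lithium enolate of 9 (C4–OLi, C3=C4; C2 as in 9) | COc1cc([C@H]2Oc3c(OC)cccc3C(O[Li])=C2)ccc1O[Si](C)(C)C(C)(C)C | intermediate (not isolated)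
11 | (2S)-2-[4-(tert-butyldimethylsilyloxy)-3-methoxyphenyl]-8-methoxy-3-(trifluoroacetyl)-2,3-dihydro-4H-chromen-4-one (C3 epimers and enol form) | COc1cc([C@H]2Oc3c(OC)cccc3C(=O)C2C(=O)C(F)(F)F)ccc1O[Si](C)(C)C(C)(C)C | intermediate (not isolated)
12 | (2R)-2-[4-(tert-butyldimethylsilyloxy)-3-methoxyphenyl]-3-diazo-8-methoxy-2,3-dihydro-4H-chromen-4-one (same spatial arrangement at C2 as 9) | COc1cc([C@H]2Oc3c(OC)cccc3C(=O)C2=[N+]=[N-])ccc1O[Si](C)(C)C(C)(C)C | intermediate (precursor of the key step)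
13 | 2-[4-(tert-butyldimethylsilyloxy)-3-methoxyphenyl]-7-methoxy-3-(oxomethylidene)-2,3-dihydro-1-benzofuran (ketene; C2 as in 12) | COc1cc([C@H]2Oc3c(OC)cccc3C2=C=O)ccc1O[Si](C)(C)C(C)(C)C | intermediate (not isolated)
14 | 3-[hydroxy(methoxy)methylidene]-2-[4-(tert-butyldimethylsilyloxy)-3-methoxyphenyl]-7-methoxy-2,3-dihydro-1-benzofuran (ester enol; C2 as in 12) | COc1cc([C@H]2Oc3c(OC)cccc3C2=C(O)OC)ccc1O[Si](C)(C)C(C)(C)C | intermediate (not isolated)
15 | methyl (2S,3R)-2-[4-(tert-butyldimethylsilyloxy)-3-methoxyphenyl]-7-methoxy-2,3-dihydro-1-benzofuran-3-carboxylate (2,3-cis) | COc1cc([C@H]2Oc3c(OC)cccc3[C@H]2C(=O)OC)ccc1O[Si](C)(C)C(C)(C)C | intermediate (product of the key step)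
16 | [(2S,3S)-2-[4-(tert-butyldimethylsilyloxy)-3-methoxyphenyl]-7-methoxy-2,3-dihydro-1-benzofuran-3-yl]methanol (2,3-cis) | COc1cc([C@H]2Oc3c(OC)cccc3[C@H]2CO)ccc1O[Si](C)(C)C(C)(C)C | intermediate
17 | 4-[(2S,3S)-3-(hydroxymethyl)-7-methoxy-2,3-dihydro-1-benzofuran-2-yl]-2-methoxyphenol | COc1cc([C@H]2Oc3c(OC)cccc3[C@H]2CO)ccc1O | intermediate (not isolated)
18 | [(2S,3S)-2-(4-acetoxy-3-methoxyphenyl)-7-methoxy-2,3-dihydro-1-benzofuran-3-yl]methyl acetate | COc1cc([C@H]2Oc3c(OC)cccc3[C@H]2COC(C)=O)ccc1OC(C)=O | intermediate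
19 | [(2S,3S)-2-(4-acetoxy-3-methoxyphenyl)-7-methoxy-5-(4,4,5,5-tetramethyl-1,3,2-dioxaborolan-2-yl)-2,3-dihydro-1-benzofuran-3-yl]methyl acetate | COc1cc([C@H]2Oc3c(OC)cc(B4OC(C)(C)C(C)(C)O4)cc3[C@H]2COC(C)=O)ccc1OC(C)=O | intermediate
20 | potassium [(2S,3S)-3-(acetoxymethyl)-2-(4-acetoxy-3-methoxyphenyl)-7-methoxy-2,3-dihydro-1-benzofuran-5-yl]trifluoroborate | [K+].COc1cc([C@H]2Oc3c(OC)cc([B-](F)(F)F)cc3[C@H]2COC(C)=O)ccc1OC(C)=O | intermediate
21 | syringaldehyde (4-hydroxy-3,5-dimethoxybenzaldehyde) | COc1cc(C=O)cc(OC)c1O | starting material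
22 | 4-formyl-2,6-dimethoxyphenyl 2,2-dimethylpropanoate | COc1cc(C=O)cc(OC)c1OC(=O)C(C)(C)C | intermediate
23 | (5R)-5-{[(1R,2S,5R)-5-methyl-2-(propan-2-yl)cyclohexyl]oxy}furan-2(5H)-one | O=C1C=C[C@H](O[C@@H]2C[C@H](C)CC[C@H]2C(C)C)O1 | starting material
24 | (4S,5R)-4-(1,3-dioxolan-2-yl)-5-{[(1R,2S,5R)-5-methyl-2-(propan-2-yl)cyclohexyl]oxy}oxolan-2-one (4,5-trans) | O=C1O[C@@H](O[C@@H]2C[C@H](C)CC[C@H]2C(C)C)[C@H](C3OCCO3)C1 | intermediate
25 | lithium enolate of 24 (C2–OLi, C2=C3) | [Li]OC1=C[C@@H](C3OCCO3)[C@H](O[C@@H]2C[C@H](C)CC[C@H]2C(C)C)O1 | intermediate (not isolated)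
26 | (3S,4S,5R)-3-{[3,5-dimethoxy-4-(pivaloyloxy)phenyl](hydroxy)methyl}-4-(1,3-dioxolan-2-yl)-5-menthyloxyoxolan-2-one (3,4-trans, 4,5-trans; carbinol epimers) | O=C1O[C@@H](O[C@@H]2C[C@H](C)CC[C@H]2C(C)C)[C@H](C3OCCO3)[C@H]1C(O)c4cc(OC)c(OC(=O)C(C)(C)C)c(OC)c4 | intermediate
27 | (2R,3R)-2-(1,3-dioxolan-2-yl)-3-[hydroxy(4-hydroxy-3,5-dimethoxyphenyl)methyl]butane-1,4-diol (carbinol epimers) | OC[C@@H]([C@H](CO)C2OCCO2)C(O)c1cc(OC)c(O)c(OC)c1 | intermediate (not isolated)
28 | (1R,5R,6S)-6-(4-hydroxy-3,5-dimethoxyphenyl)-3,7-dioxabicyclo[3.3.0]octan-2-ol (cis-fused, aryl exo, both anomers) | OC1OC[C@H]2[C@@H]1CO[C@@H]2c3cc(OC)c(O)c(OC)c3 | intermediate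
29 | (1R,5R,6S)-6-(4-acetoxy-3,5-dimethoxyphenyl)-3,7-dioxabicyclo[3.3.0]octan-2-yl acetate (both anomers) | CC(=O)OC1OC[C@H]2[C@@H]1CO[C@@H]2c3cc(OC)c(OC(C)=O)c(OC)c3 | intermediate
30 | [(2S,3S)-3-(acetoxymethyl)-2-(4-acetoxy-3-methoxyphenyl)-7-methoxy-2,3-dihydro-1-benzofuran-5-yl]difluoroborane | COc1cc([C@H]2Oc3c(OC)cc(B(F)F)cc3[C@H]2COC(C)=O)ccc1OC(C)=O | intermediate (not isolated)
31 | (1R,5R,6S)-6-(4-acetoxy-3,5-dimethoxyphenyl)-3,7-dioxabicyclo[3.3.0]oct-2-en-3-ium (oxocarbenium ion, C2=O3+) | C1=[O+]C[C@H]2[C@@H]1CO[C@@H]2c3cc(OC)c(OC(C)=O)c(OC)c3 | intermediate (not isolated)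
32 | [(2S,3S)-2-(4-acetoxy-3-methoxyphenyl)-5-[(1R,2S,5R,6S)-6-(4-acetoxy-3,5-dimethoxyphenyl)-3,7-dioxabicyclo[3.3.0]octan-2-yl]-7-methoxy-2,3-dihydro-1-benzofuran-3-yl]methyl acetate | COc1cc([C@H]2Oc3c(OC)cc([C@H]4OC[C@H]5[C@@H]4CO[C@@H]5c6cc(OC)c(OC(C)=O)c(OC)c6)cc3[C@H]2COC(C)=O)ccc1OC(C)=O | intermediate
33 | 4-[(2S,3S)-5-[(1R,2S,5R,6S)-6-(4-hydroxy-3,5-dimethoxyphenyl)-3,7-dioxabicyclo[3.3.0]octan-2-yl]-3-(hydroxymethyl)-7-methoxy-2,3-dihydro-1-benzofuran-2-yl]-2-methoxyphenol | COc1cc([C@H]2Oc3c(OC)cc([C@H]4OC[C@H]5[C@@H]4CO[C@@H]5c4cc(OC)c(O)c(OC)c4)cc3[C@H]2CO)ccc1O | target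

**Step count**

Total step count: 17.
Longest linear sequence: 11 steps (steps 2, 3, 4, 5, 6, 7, 8, 9, 10, 16, 17, from 4-bromo-2-methoxyphenol). The furofuran branch is 6 steps long (steps 12–17).

**Steps most likely to fail, with fallbacks**

Step 6. Two processes could spoil it: loss of facial control when the ester enol ketonises, which would erode the cis relationship at C2/C3, and hydrogen migration from C2 in place of aryl-carbon migration, which would give the flavone. The fallback abandons the ring contraction, builds the same cis ester by carbene C–H insertion, sets out from aryl bromide 5 and returns at ester 15. Bromine–lithium exchange of 5 (n-BuLi, THF, −78 °C) and quenching with DMF would give 4-(tert-butyldimethylsilyloxy)-3-methoxybenzaldehyde F1, which NaBH4 in MeOH would reduce to [4-(tert-butyldimethylsilyloxy)-3-methoxyphenyl]methanol F2. Mitsunobu etherification (PPh3, diisopropyl azodicarboxylate, THF) with commercial methyl (2-hydroxy-3-methoxyphenyl)acetate would give methyl 2-(2-{[4-(tert-butyldimethylsilyloxy)-3-methoxyphenyl]methoxy}-3-methoxyphenyl)acetate F3. Diazo transfer (4-acetamidobenzenesulfonyl azide, DBU, MeCN) would give methyl 2-diazo-2-(2-{[4-(tert-butyldimethylsilyloxy)-3-methoxyphenyl]methoxy}-3-methoxyphenyl)acetate F4. Intramolecular insertion of the rhodium carbene into the benzylic C–H bond under dirhodium tetrakis[N-phthaloyl-(R)-tert-leucinate], Rh2(R-PTTL)4 (or its enantiomer, whichever gives the 2S,3R series), in toluene at −60 °C, a reaction known to favour cis-2-aryl-2,3-dihydrobenzofuran-3-carboxylates, would then lead to 15.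

Step 16. The oxocarbenium ion could attack methoxylated ring positions that carry no boron (Friedel–Crafts), the trifluoroborate could be protodeboronated, or the Lewis acid could open a benzylic ether bond. The fallback replaces the oxocarbenium coupling by carbonyl addition and a separate ring closure, sets out from trifluoroborate 20 and lactol 28, and returns at target 33. Rhodium-catalysed 1,2-addition of 20 to the open hydroxy-aldehyde form of 28 (Rh(acac)(CO)2, 1,1'-bis(diphenylphosphino)ferrocene, DME/H2O, 80 °C) would give [(2S,3S)-2-(4-acetoxy-3-methoxyphenyl)-5-{hydroxy[(3R,4R,5S)-5-(4-hydroxy-3,5-dimethoxyphenyl)-4-(hydroxymethyl)oxolan-3-yl]methyl}-7-methoxy-2,3-dihydro-1-benzofuran-3-yl]methyl acetate F5 as a carbinol mixture. Catalytic camphorsulfonic acid in CH2Cl2 at rt would ionise this doubly benzylic-type carbinol and close the second tetrahydrofuran under thermodynamic control (aryl exo) to [(2S,3S)-2-(4-acetoxy-3-methoxyphenyl)-5-[(1R,2S,5R,6S)-6-(4-hydroxy-3,5-dimethoxyphenyl)-3,7-dioxabicyclo[3.3.0]octan-2-yl]-7-methoxy-2,3-dihydro-1-benzofuran-3-yl]methyl acetate F6. Methanolysis as in step 17 would then give 33.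

Step 5. The enolate could expel the ring phenoxide (retro-oxa-Michael opening), and re-closure would lose enantiopurity at C2; acyl transfer to the hindered enolate could also stall. The fallback avoids any enolate, sets out from flavanone 9 and returns at diazo ketone 12. Acid-mediated nitrosation at C3 (3-methylbutyl nitrite, Me3SiCl, CH2Cl2, −20 °C) would give (2R)-2-[4-(tert-butyldimethylsilyloxy)-3-methoxyphenyl]-3-(hydroxyimino)-8-methoxy-2,3-dihydro-4H-chromen-4-one F7, in which C3 is sp2 and no carbanion can form next to the ring oxygen. The Forster reaction of this oxime with chloramine (aq. NH3, NaOCl, 0 °C) would then give 12.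

**Further compounds**

F1 | step 6 | 4-(tert-butyldimethylsilyloxy)-3-methoxybenzaldehyde | COc1cc(C=O)ccc1O[Si](C)(C)C(C)(C)C
F2 | step 6 | [4-(tert-butyldimethylsilyloxy)-3-methoxyphenyl]methanol | COc1cc(CO)ccc1O[Si](C)(C)C(C)(C)C
F3 | step 6 | methyl 2-(2-{[4-(tert-butyldimethylsilyloxy)-3-methoxyphenyl]methoxy}-3-methoxyphenyl)acetate | COC(=O)Cc1cccc(OC)c1OCc1ccc(O[Si](C)(C)C(C)(C)C)c(OC)c1
F4 | step 6 | methyl 2-diazo-2-(2-{[4-(tert-butyldimethylsilyloxy)-3-methoxyphenyl]methoxy}-3-methoxyphenyl)acetate | COC(=O)C(=[N+]=[N-])c1cccc(OC)c1OCc1ccc(O[Si](C)(C)C(C)(C)C)c(OC)c1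
F5 | step 16 | [(2S,3S)-2-(4-acetoxy-3-methoxyphenyl)-5-{hydroxy[(3R,4R,5S)-5-(4-hydroxy-3,5-dimethoxyphenyl)-4-(hydroxymethyl)oxolan-3-yl]methyl}-7-methoxy-2,3-dihydro-1-benzofuran-3-yl]methyl acetate (carbinol epimers) | COc1cc([C@H]2Oc3c(OC)cc(C(O)[C@H]4CO[C@H](c5cc(OC)c(O)c(OC)c5)[C@H]4CO)cc3[C@H]2COC(C)=O)ccc1OC(C)=O
F6 | step 16 | [(2S,3S)-2-(4-acetoxy-3-methoxyphenyl)-5-[(1R,2S,5R,6S)-6-(4-hydroxy-3,5-dimethoxyphenyl)-3,7-dioxabicyclo[3.3.0]octan-2-yl]-7-methoxy-2,3-dihydro-1-benzofuran-3-yl]methyl acetate | COc1cc([C@H]2Oc3c(OC)cc([C@H]4OC[C@H]5[C@@H]4CO[C@@H]5c6cc(OC)c(O)c(OC)c6)cc3[C@H]2COC(C)=O)ccc1OC(C)=O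
F7 | step 5 | (2R)-2-[4-(tert-butyldimethylsilyloxy)-3-methoxyphenyl]-3-(hydroxyimino)-8-methoxy-2,3-dihydro-4H-chromen-4-one | COc1cc([C@H]2Oc3c(OC)cccc3C(=O)C2=NO)ccc1O[Si](C)(C)C(C)(C)C
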